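The route rests on disconnecting the O1–C8a bond of the chromone. In ring A, C8a is ortho to the C4 carbonyl of ring C, so a fluorine at C8a behaves as a vinylogous acyl fluoride. The enolate oxygen of a 2-benzyloxy-1,3-diketone displaces it by addition–elimination, closing the pyranone ring in one operation and fixing beforehand which ring-A carbon carries O1, so the usual doubt between C6 and C8 substitution never comes up. The precursor is that diketone: a 2-fluoro-4,6-dimethoxyphenyl ketone bearing the (R)-1-(4-benzyloxyphenyl)ethyl group at C3 (future C8, set by asymmetric hydrogenation), joined through a benzyloxy-substituted carbon to a 4-methoxybenzoyl group.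

Key step: step 7

Remarks and assumptions
- Structure check: the target is 3,5-dihydroxy-8-[(1R)-1-(4-hydroxyphenyl)ethyl]-7-methoxy-2-(4-methoxyphenyl)chromen-4-one. At the benzylic carbon the CIP order is ring-A carbon > 4-oxyphenyl > CH3 > H in every compound from 5 to 15, so the descriptor stays R. The structures of 13 and 14 are consistent with the target and needed no correction.
- Design: the glycolyl ketone is introduced by bromination, bromine–lithium exchange and an N-methoxy-N-methylamide, not by Lewis-acid acylation with an α-benzyloxyacetyl chloride. The acylium ion of that chloride loses CO easily to a benzyloxymethyl cation and can also cyclise onto its own benzyl ring, and two benzyl ethers would have to survive a strong Lewis acid.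
- Design: both removable oxygen groups are benzyl ethers, so one BCl3 operation ends the synthesis.
- Assumption: the sense of induction of the iridium catalyst on alkene 4 cannot be predicted with confidence. Both ligand antipodes are available; the one that gives (R)-5 is to be identified in a first run (absolute configuration to be checked, for example by X-ray on bromide 6).
- Assumption: amide 7 is taken as a catalogue compound.

Step 1
Reactants: 1 1-fluoro-3,5-dimethoxybenzene; 2 4-(benzyloxy)benzoyl chloride
Product: 3 [4-(benzyloxy)phenyl](2-fluoro-4,6-dimethoxyphenyl)methanone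
Conditions: SnCl4 (1.2 equiv), CH2Cl2, 0 °C → rt
Reagents that add atoms: none
Why: Friedel–Crafts acylation, in which the acyl chloride–SnCl4 complex should attack the C–H para to one methoxy group and next to the small fluorine rather than the C–H pinched between two methoxy groups, while the mild Lewis acid should leave the benzyl and methyl ethers intact.

Step 2
Reactants: 3 [4-(benzyloxy)phenyl](2-fluoro-4,6-dimethoxyphenyl)methanone
Product: 4 2-{1-[4-(benzyloxy)phenyl]ethenyl}-1-fluoro-3,5-dimethoxybenzene
Conditions: Ph3PCH3Br, NaHMDS, THF, 0 °C → 60 °C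
Reagents that add atoms: methyltriphenylphosphonium bromide, C[P+](c1ccccc1)(c1ccccc1)c1ccccc1.[Br-]
Why: Wittig methylenation of a non-enolisable diaryl ketone, with a silazide base so that no alkoxide is present to displace the carbonyl-activated fluorine.

Step 3
Reactants: 4 2-{1-[4-(benzyloxy)phenyl]ethenyl}-1-fluoro-3,5-dimethoxybenzene
Product: 5 2-{(1R)-1-[4-(benzyloxy)phenyl]ethyl}-1-fluoro-3,5-dimethoxybenzene
Conditions: H2 (50 bar), [Ir(cod)(L*)]BArF (1–2 mol %, L* = PHOX-type phosphine–oxazoline, antipode giving R), CH2Cl2, rt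
Reagents that add atoms: none
Why: Iridium-catalysed asymmetric hydrogenation of a 1,1-diarylethene, in which the 2-fluoro-6-methoxyaryl ring is twisted out of the alkene plane while the 4-benzyloxyphenyl ring stays conjugated, so the chiral P,N pocket can tell the two aryl groups apart and should deliver H2 to one face to set the (R) centre; aryl fluoride and benzyl ether are inert to the homogeneous catalyst.

Step 4
Reactants: 5 2-{(1R)-1-[4-(benzyloxy)phenyl]ethyl}-1-fluoro-3,5-dimethoxybenzene
Product: 6 1-bromo-3-{(1R)-1-[4-(benzyloxy)phenyl]ethyl}-2-fluoro-4,6-dimethoxybenzene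
Conditions: NBS (1.0 equiv), MeCN, 0 °C, dark
Reagents that add atoms: N-bromosuccinimide, O=C1CCC(=O)N1Br
Why: Electrophilic aromatic bromination, in which the dimethoxylated ring is by far the most electron-rich and its open position next to fluorine and para to a methoxy group should react in preference to the position buttressed between two methoxy groups.

Step 5
Reactants: 6 1-bromo-3-{(1R)-1-[4-(benzyloxy)phenyl]ethyl}-2-fluoro-4,6-dimethoxybenzene; 7 2-(benzyloxy)-N-methoxy-N-methylacetamide
Product: 10 2-(benzyloxy)-1-(3-{(1R)-1-[4-(benzyloxy)phenyl]ethyl}-2-fluoro-4,6-dimethoxyphenyl)ethan-1-one, via aryllithium 8 (not isolated), via lithium hemiaminal alkoxide 9 (not isolated)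
Conditions: n-BuLi (1.05 equiv), THF, −78 °C; then 7, −78 → −40 °C; 1 M HCl
Reagents that add atoms: none
Why: Bromine–lithium exchange followed by Weinreb ketone synthesis, in which the ortho-fluoroaryllithium is kept at −78 °C so that it does not eliminate LiF and the chelated tetrahedral adduct prevents over-addition until the acidic quench.

Step 6
Reactants: 10 2-(benzyloxy)-1-(3-{(1R)-1-[4-(benzyloxy)phenyl]ethyl}-2-fluoro-4,6-dimethoxyphenyl)ethan-1-one; 11 4-methoxybenzoyl chloride
Product: 13 2-(benzyloxy)-1-(3-{(1R)-1-[4-(benzyloxy)phenyl]ethyl}-2-fluoro-4,6-dimethoxyphenyl)-3-(4-methoxyphenyl)propane-1,3-dione (chelated enol), via lithium enolate 12 (not isolated)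
Conditions: LiHMDS (2.1 equiv), THF, −78 °C; then 11, −78 → 0 °C; dilute HCl
Reagents that add atoms: none
Why: Claisen-type C-acylation of a ketone enolate with an acid chloride, in which the chelated lithium enolate is acylated at carbon and the second equivalent of base converts the more acidic 1,3-diketone into its enolate, which stops further acylation, while the bulky silazide does not attack the C–F bond.

Step 7
Reactants: 13 2-(benzyloxy)-1-(3-{(1R)-1-[4-(benzyloxy)phenyl]ethyl}-2-fluoro-4,6-dimethoxyphenyl)-3-(4-methoxyphenyl)propane-1,3-dione (chelated enol)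
Product: 14 3-(benzyloxy)-8-{(1R)-1-[4-(benzyloxy)phenyl]ethyl}-5,7-dimethoxy-2-(4-methoxyphenyl)-4H-chromen-4-one
Conditions: K2CO3 (3 equiv), dry DMF, 90 °C (Cs2CO3, DMSO if slow)
Reagents that add atoms: none
Why: Carbonate turns diketone 13 into its enolate, whose oxygen on the anisyl-bearing carbon adds to C8a, the fluorinated ring-A carbon ortho to the C4 carbonyl, giving a cyclohexadienyl (Meisenheimer-type) anion whose charge runs through C4a into the C4 carbonyl; loss of fluoride then restores the arene. The closest known reaction type is the base-mediated intramolecular SNAr of 1-(2-haloaryl)-1,3-diketones to chromones and flavones. The pyranone ring closes in a 6-endo-trig addition–elimination, that is an oxa-Michael addition across the C4a=C8a bond followed by β-loss of fluoride. No stereocentre is formed, and the benzylic centre at C8 has no hydrogen acidic enough for carbonate to remove. The step needs O-arylation by the correct enolate oxygen and substitution of fluorine rather than of the methoxy group at C5: the central carbon and the other oxygen could only close a four-membered ring, and fluoride is by far the better SNAr nucleofuge than methoxide. Both methoxy groups sit meta to C8a and so put no charge on the attacked carbon, although as ortho/para donors to the ketone they weaken its pull, which is why fluorine and a dipolar aprotic solvent are used.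

Step 8
Reactants: 14 3-(benzyloxy)-8-{(1R)-1-[4-(benzyloxy)phenyl]ethyl}-5,7-dimethoxy-2-(4-methoxyphenyl)-4H-chromen-4-one
Product: 15 3,5-dihydroxy-8-[(1R)-1-(4-hydroxyphenyl)ethyl]-7-methoxy-2-(4-methoxyphenyl)-4H-chromen-4-one
Conditions: BCl3 (8 equiv), C6HMe5 (6 equiv), CH2Cl2, −78 → 0 °C; aqueous work-up
Reagents that add atoms: none
Why: Lewis-acid ether cleavage, in which BCl3 with pentamethylbenzene as benzyl-cation scavenger should remove both benzyl ethers and chelation of boron between the C4 carbonyl and O5 should confine demethylation to the 5-methoxy group, leaving the 7- and 4'-methyl ethers and the benzylic stereocentre untouched.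

Compound list
1 | 1-fluoro-3,5-dimethoxybenzene | COc1cc(F)cc(OC)c1 | starting material
2 | 4-(benzyloxy)benzoyl chloride | O=C(Cl)c1ccc(OCc2ccccc2)cc1 | starting material
3 | [4-(benzyloxy)phenyl](2-fluoro-4,6-dimethoxyphenyl)methanone | COc1cc(F)c(C(=O)c2ccc(OCc3ccccc3)cc2)c(OC)c1 | intermediate
4 | 2-{1-[4-(benzyloxy)phenyl]ethenyl}-1-fluoro-3,5-dimethoxybenzene | C=C(c1ccc(OCc2ccccc2)cc1)c1c(F)cc(OC)cc1OC | intermediate
5 | 2-{(1R)-1-[4-(benzyloxy)phenyl]ethyl}-1-fluoro-3,5-dimethoxybenzene | COc1cc(OC)c([C@H](C)c2ccc(OCc3ccccc3)cc2)c(F)c1 | intermediate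
6 | 1-bromo-3-{(1R)-1-[4-(benzyloxy)phenyl]ethyl}-2-fluoro-4,6-dimethoxybenzene | COc1cc(OC)c([C@H](C)c2ccc(OCc3ccccc3)cc2)c(F)c1Br | intermediate
7 | 2-(benzyloxy)-N-methoxy-N-methylacetamide | CON(C)C(=O)COCc1ccccc1 | starting material
8 | (3-{(1R)-1-[4-(benzyloxy)phenyl]ethyl}-2-fluoro-4,6-dimethoxyphenyl)lithium, formed in the flask | [Li]c1c(F)c([C@H](C)c2ccc(OCc3ccccc3)cc2)c(OC)cc1OC | intermediate
9 | lithium alkoxide of the N-methoxy-N-methyl hemiaminal from 8 and 7 (new carbinol carbon undefined), formed in the flask | [Li]OC(COCc1ccccc1)(N(C)OC)c1c(F)c([C@H](C)c2ccc(OCc3ccccc3)cc2)c(OC)cc1OC | intermediate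
10 | 2-(benzyloxy)-1-(3-{(1R)-1-[4-(benzyloxy)phenyl]ethyl}-2-fluoro-4,6-dimethoxyphenyl)ethan-1-one | O=C(COCc1ccccc1)c1c(F)c([C@H](C)c2ccc(OCc3ccccc3)cc2)c(OC)cc1OC | intermediate
11 | 4-methoxybenzoyl chloride | COc1ccc(C(=O)Cl)cc1 | starting material
12 | chelated lithium (Z)-enolate of ketone 10, formed in the flask | [Li]O/C(=C\OCc1ccccc1)c1c(F)c([C@H](C)c2ccc(OCc3ccccc3)cc2)c(OC)cc1OC | intermediate
13 | 2-(benzyloxy)-1-(3-{(1R)-1-[4-(benzyloxy)phenyl]ethyl}-2-fluoro-4,6-dimethoxyphenyl)-3-(4-methoxyphenyl)propane-1,3-dione, written as the chelated enol with the OH on the anisyl-bearing carbon | O/C(c1ccc(OC)cc1)=C(\C(=O)c1c(F)c([C@H](C)c2ccc(OCc3ccccc3)cc2)c(OC)cc1OC)OCc1ccccc1 | intermediate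
14 | 3-(benzyloxy)-8-{(1R)-1-[4-(benzyloxy)phenyl]ethyl}-5,7-dimethoxy-2-(4-methoxyphenyl)-4H-chromen-4-one | COc1ccc(-c2oc3c([C@H](C)c4ccc(OCc5ccccc5)cc4)c(OC)cc(OC)c3c(=O)c2OCc2ccccc2)cc1 | intermediate
15 | 3,5-dihydroxy-8-[(1R)-1-(4-hydroxyphenyl)ethyl]-7-methoxy-2-(4-methoxyphenyl)-4H-chromen-4-one | COc1ccc(-c2oc3c([C@H](C)c4ccc(O)cc4)c(OC)cc(O)c3c(=O)c2O)cc1 | target

Total step count: 8
Longest linear sequence: 8 steps (1 → 15); building blocks 2, 7 and 11 are purchased.

Steps most likely to fail

Step 3. What may go wrong is poor facial discrimination between the two aryl groups, or slow turnover at the hindered alkene. The fallback sets out from 4 and replaces asymmetric catalysis by resolution. Alkene 4 is hydrogenated with an achiral homogeneous catalyst (H2, [Ir(cod)(PCy3)(py)]PF6, CH2Cl2, which keeps the benzyl ether) to racemic 2-{1-[4-(benzyloxy)phenyl]ethyl}-1-fluoro-3,5-dimethoxybenzene F1. The enantiomers are then separated by preparative supercritical-fluid chromatography on a polysaccharide chiral phase; the (R)-enantiomer is 5, where the route resumes.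

Step 7. What may go wrong is slow addition of the enolate to the donor-substituted, ortho-hindered ring, with retro-Claisen cleavage of the diketone by adventitious hydroxide taking over. The fallback sets out from 10 and makes the ring oxygen first, then closes the ring by condensation at C2.
- Fluorine is exchanged for hydroxyl with a hydroxide surrogate (acetohydroxamic acid, K2CO3, DMSO, 80 °C) to give 2-(benzyloxy)-1-(3-{(1R)-1-[4-(benzyloxy)phenyl]ethyl}-2-hydroxy-4,6-dimethoxyphenyl)ethan-1-one F2.
- The phenol is acylated with 11 (pyridine, DMAP) to give the aryl 4-methoxybenzoate F3.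
- Baker–Venkataraman rearrangement (KOH, pyridine, 50 °C) gives 2-(benzyloxy)-1-(3-{(1R)-1-[4-(benzyloxy)phenyl]ethyl}-2-hydroxy-4,6-dimethoxyphenyl)-3-(4-methoxyphenyl)propane-1,3-dione F4.
- Acid cyclodehydration (cat. H2SO4, AcOH, 60 °C) gives 14, where the route resumes.

Step 8. What may go wrong is incomplete cleavage of the chelated 5-methyl ether once boron is bound at O3/O4, or transfer of benzyl cations to the electron-rich C6 of ring A. The fallback sets out from 14 and separates the two kinds of cleavage. Hydrogenolysis (H2, Pd/C, EtOAc–MeOH, rt) gives 3-hydroxy-8-[(1R)-1-(4-hydroxyphenyl)ethyl]-5,7-dimethoxy-2-(4-methoxyphenyl)-4H-chromen-4-one F5. Chelation-controlled 5-O-demethylation (AlCl3, MeCN, 60 °C, or BCl3, CH2Cl2, 0 °C) then gives 15.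

Further compounds
F1 | step 3 | racemic 2-{1-[4-(benzyloxy)phenyl]ethyl}-1-fluoro-3,5-dimethoxybenzene | COc1cc(OC)c(C(C)c2ccc(OCc3ccccc3)cc2)c(F)c1
F2 | step 7 | 2-(benzyloxy)-1-(3-{(1R)-1-[4-(benzyloxy)phenyl]ethyl}-2-hydroxy-4,6-dimethoxyphenyl)ethan-1-one | O=C(COCc1ccccc1)c1c(O)c([C@H](C)c2ccc(OCc3ccccc3)cc2)c(OC)cc1OC
F3 | step 7 | 2-[(benzyloxy)acetyl]-6-{(1R)-1-[4-(benzyloxy)phenyl]ethyl}-3,5-dimethoxyphenyl 4-methoxybenzoate | O=C(COCc1ccccc1)c1c(OC(=O)c2ccc(OC)cc2)c([C@H](C)c2ccc(OCc3ccccc3)cc2)c(OC)cc1OC
F4 | step 7 | 2-(benzyloxy)-1-(3-{(1R)-1-[4-(benzyloxy)phenyl]ethyl}-2-hydroxy-4,6-dimethoxyphenyl)-3-(4-methoxyphenyl)propane-1,3-dione | COc1ccc(C(=O)C(OCc2ccccc2)C(=O)c2c(O)c([C@H](C)c3ccc(OCc4ccccc4)cc3)c(OC)cc2OC)cc1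
F5 | step 8 | 3-hydroxy-8-[(1R)-1-(4-hydroxyphenyl)ethyl]-5,7-dimethoxy-2-(4-methoxyphenyl)-4H-chromen-4-one | COc1ccc(-c2oc3c([C@H](C)c4ccc(O)cc4)c(OC)cc(OC)c3c(=O)c2O)cc1
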